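Atom locants C1–C13 below are those of the target as defined in the first section; compound numbers are those of the steps and the compound list.

## Analysis of the target

- The target is a germacrane-type sesquiterpene lactone. Its ten-membered carbocycle runs C1 and C2 (methylenes), C3 (ketone), C4 (methyl-bearing methine), C5 (methylene), C6 (acyloxy methine), C7, C8, C9 (ylidene CH) and C10 (tertiary carbinol). It is fused along C7–C8 to a butenolide whose α-carbon C11 carries the acetoxymethyl carbon C13 and whose carbonyl is C12.
- The C8=C9 bond is Z (lactone oxygen cis to C10), which makes it an E double bond inside the ten-membered ring.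
- There are three stereocentres. C4 (S) and C6 (R) are 1,3-related on one flank of the planar dienyl lactone; C10 (R) sits alone on the other flank, so no direct relay links C10 to the C4/C6 pair.
- Sensitive groups are the enol (dienyl) lactone, which bases and nucleophiles attack, and C4, which is epimerisable next to the C3 ketone. The tertiary allylic C10 alcohol can close on the C3 ketone as a hemiketal. The C13 acetate is allylic, and the C6 senecioate can deconjugate.
- The difficulties are the strained medium ring with its E alkene and the control of C6 relative to the remote C10 centre.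
- The strategy rests on the C6–C7 bond. It joins an oxygenated sp3 carbon to the β-carbon of the butenolide, which is the bond an alkenyl-metal at C7 makes with an aldehyde at C6. It is also a ring bond, so forming it closes the ten-membered ring and creates the C6 carbinol in one step.

## Retrosynthetic reasoning

**Esters last (30 to 26).** The two acyl C–O bonds are cut first. The C13 acetate of 30 comes from primary alcohol 29, which comes from silyl ether 28; the C6 senecioate of 28 comes from secondary alcohol 26 and acid chloride 27. The allylic acetate and the deconjugation-prone senecioate are thus never exposed to organometallic or oxidising steps. The forward steps must acylate the secondary C6 hydroxyl in the presence of the tertiary C10 hydroxyl, then the primary C13 hydroxyl likewise.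

**Ring closure at C6–C7 (26 to 23).** Cutting C6–C7 opens the ten-membered ring to keto aldehyde 23, which carries an iodide on C7 and an aldehyde at C6. This cut is preferred over any other ring bond because it removes the ring and a stereocentre together and leaves a chain whose remaining stereocentres (C4, C10) are already in place. The forward reaction has to turn the C7–I bond into a nucleophile that adds to the aldehyde but not to the C3 ketone or the lactone, and it has to choose the Si face of the aldehyde.

**Oxidation level (23 to 21 to 20).** The C3 ketone and C6 aldehyde are taken back to the secondary and primary alcohols of triol 21, and these to the triethylsilyl ethers of 20. The 1,4-dicarbonyl unit is therefore generated only one step before it is used, and C4 is not epimerisable until then. The forward double oxidation must avoid lactol formation from the 1,4-diol.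

**Ylidene bond C8=C9 (20 to 12 + 17).** Cutting C8=C9 as an aldol condensation separates the chain aldehyde 12 (C9 to C6) from iodobutenolide 17 (C7, C8, C11, C12, C13). This is the only disconnection that makes the chain and the heterocycle independent, and the Z geometry is the thermodynamic one because C10 avoids the iodine on C7. The forward step must add the γ-carbon of 17 to a hindered α-quaternary aldehyde and then eliminate.

**Butenolide 17 (17 to 16 to 15 to 14 to 13).** The lactone C–O bond and the C7–I bond of 17 are cut together as an iodolactonisation of allenoate 16. The ester carbon of 16 is removed as a carbonylation of propargylic carbonate 15, which comes from monosilyl ether 14 of diol 13. All four carbons of 13 end up in the butenolide; C12 is added by carbonylation.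

**Chain aldehyde 12 (12 to 10 to 9 to 7).** The C9 aldehyde is taken back to the vinyl group of 10 (ozonolysis), the silyl ethers to diol 9, and the C6 hydroxyl of 9 to the terminal alkene of 7 (hydroboration). Forward, the hydroboration must choose the C5=C6 vinyl group over the hindered vinyl group on C10.

**C3–C4 bond (7 to 4 + 5).** Cutting C3–C4 as a crotylation gives aldehyde 4 and crotylboronate 5. This sets C4 by catalyst control in the step that also brings in C5 and C6. The C3 carbinol centre formed alongside is later oxidised away.

**Chiral pool (4 to 3 to 2 to 1).** Aldehyde 4 comes from epoxide 3 by oxidative cleavage, 3 from silyl ether 2 by epoxidation of the trisubstituted alkene, and 2 from 1. Compound 1 supplies C9, C10 with its methyl group and correct configuration, C1, C2 and C3, so the C10 centre is never made, only carried.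

## Alternatives that were turned down

**Alternative 1: carbon monoxide as C12.**
- Disconnection: C11–C12 and C12–O of the lactone.
- Forward key step: zerovalent palladium inserts into the C11–I bond of the ten-membered Z-β-iodoenone A2; carbon monoxide inserts, and the C8 enol oxygen closes the lactone to give the tris-silyl ether A1 with the C8=C9 ylidene in place.
- For it: the butenolide is made last, so no β-iodo dienyl lactone has to be carried; C6 can be set before the ring exists; and C12 comes from the cheapest possible source. On these points it is stronger than the chosen route.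
- Against it: A2 is itself a ten-membered ring with a stereodefined tetrasubstituted exocyclic iodoalkene and three oxygenated carbons. The ring-closure problem is only postponed to an unspecified earlier step, and the tetrasubstituted Z-iodoalkene has no obvious stereoselective source. The carbonylation also needs base with the epimerisable C4 centre present.
- Comparison: the chosen route closes the ring and sets C6 in one step from an open chain assembled from two simple fragments.

**Alternative 2: oxy-Cope ring expansion.**
- Disconnection: C1–C10, made while C3–C8 of a six-membered ring is broken.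
- Forward key step: the C3 potassium alkoxide of the cyclohexane-fused butenolide A4 undergoes a [3,3] shift that gives the ten-membered ring A3, with the C3 ketone emerging from the enolate and C8=C9 formed directly.
- For it: there is no entropic penalty for medium-ring formation, the E ring alkene follows from the chair transition state, and no high dilution is needed. In reliability of the ring-forming event it is stronger than the chosen route.
- Against it: A4 has two adjacent fully substituted carbons (C3, C8), an enol-ether alkenyl group of defined geometry and a γ,γ-disubstituted butenolide, which costs many steps. The fused lactone holds the C8 alkenyl group away from the ideal chair arrangement. The strongly basic alkoxide sits next to a lactone and β to the C6 silyloxy group, and C10 depends on chirality transfer from the enol-ether geometry.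
- Comparison: the chosen route takes C10 intact from the chiral pool and needs far fewer steps before ring closure.

**Alternative 3: allylchromium closure at C5–C6, then relay from C6 to C4.**
- Disconnection: C5–C6.
- Forward key step: CrCl2 converts the allylic bromide of the 2-(bromomethyl)enone A6 into an allylchromium that adds to the C6 aldehyde on the butenolide, giving A5 with a C4 exocyclic methylene.
- For it: allylchromium additions need no nickel, are more nucleophilic and are well established for ten-membered rings, and C4 is not carried as an epimerisable centre before ring closure. On ring-closure reliability this is as strong as or stronger than the chosen route.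
- Against it: A6 combines a formyl group on an electron-poor butenolide with a bromomethyl enone, two highly electrophilic groups. C6 must be set without any help from C4. C4 must then be set by conjugate reduction of the exocyclic enone under 1,3-relay from C6, in competition with reduction of the dienyl lactone. At least two further steps follow ring closure.
- Comparison: the chosen route sets C4 early under catalyst control and lets it bias C6; after ring closure only acylations and one deprotection remain.

Key step: step 15

## Remarks before the steps

- Assumption: the target is taken as the open 10-hydroxy-3-ketone that is drawn; its ring–chain equilibrium with the C3/C10 hemiketal is a property of the compound and is not addressed by separate steps.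
- Protecting groups: C13 is carried as a tert-butyldiphenylsilyl ether, so that the triethylsilyl ethers at C3, C6 and C10 can be removed cleanly in its presence. C10 is silylated only up to step 13; the key step runs with the free C10 hydroxyl.

## Steps

Step 1
Reactants: 1 (R)-linalool
Product: 2 (3R)-3,7-dimethyl-3-(triethylsilyloxy)octa-1,6-diene
Conditions: TESOTf, 2,6-lutidine, CH2Cl2, −78 to 0 °C
Reagents that add atoms: triethylsilyl triflate, CC[Si](CC)(CC)OS(=O)(=O)C(F)(F)F
Why: Silylation of the hindered tertiary alcohol with a silyl triflate. The ether prevents the hydroxyl from opening the epoxide of step 2 and adds bulk next to the C9 vinyl group.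

Step 2
Reactants: 2 (3R)-3,7-dimethyl-3-(triethylsilyloxy)octa-1,6-diene
Product: 3 (3R)-6,7-epoxy-3,7-dimethyl-3-(triethylsilyloxy)oct-1-ene (both epimers at the epoxide CH)
Conditions: mCPBA, NaHCO3, CH2Cl2, 0 °C
Reagents that add atoms: 3-chloroperbenzoic acid, OOC(=O)c1cccc(Cl)c1
Why: Prilezhaev epoxidation. The electron-rich trisubstituted alkene reacts far faster than the monosubstituted vinyl group on an oxygen-bearing quaternary carbon. The epoxide configuration is irrelevant because both epoxide carbons are cleaved apart in step 3.

Step 3
Reactants: 3 (3R)-6,7-epoxy-3,7-dimethyl-3-(triethylsilyloxy)oct-1-ene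
Product: 4 (4R)-4-methyl-4-(triethylsilyloxy)hex-5-enal
Conditions: H5IO6, THF/Et2O, 0 °C
Reagents that add atoms: none
Why: Periodic acid opens the trisubstituted epoxide at the tertiary carbon and cleaves the resulting glycol, giving the C3 aldehyde and acetone. The vinyl group and the hindered tertiary silyl ether should survive the short exposure.

Step 4
Reactants: 4 (4R)-4-methyl-4-(triethylsilyloxy)hex-5-enal; 5 (E)-crotylboronic acid pinacol ester
Product: 7 (3S,4R,7R)-3,7-dimethyl-7-(triethylsilyloxy)nona-1,8-dien-4-ol, via borate ester 6 (not isolated)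
Conditions: (S)-TRIP [(S)-3,3′-bis(2,4,6-triisopropylphenyl)-1,1′-binaphthyl-2,2′-diyl hydrogen phosphate] (5 mol%), 4 Å MS, toluene, −30 °C; aqueous work-up
Reagents that add atoms: none
Why: Chiral phosphoric acid-catalysed crotylboration through a closed chair transition state. The E-crotyl geometry gives the anti adduct, and the (S)-catalyst is the antipode expected to deliver the crotyl group to the Si face of the aldehyde, which fixes the target C4 as S (C3 is R here and is oxidised away in step 14).

Step 5
Reactants: 7 (3S,4R,7R)-3,7-dimethyl-7-(triethylsilyloxy)nona-1,8-dien-4-ol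
Product: 9 (3S,4R,7R)-3,7-dimethyl-7-(triethylsilyloxy)non-8-ene-1,4-diol, via bis-boron adduct 8 (not isolated)
Conditions: Sia2BH (from BH3·THF and 2-methylbut-2-ene, 2.5 equiv), THF, −10 to 0 °C; then NaOH, H2O2, 0 °C to rt
Reagents that add atoms: hydrogen peroxide, OO
Why: Anti-Markovnikov hydroboration–oxidation with a bulky dialkylborane; one equivalent is consumed by the free hydroxyl. The C5=C6 vinyl group sits on a tertiary carbon. The other vinyl group sits on a fully substituted carbon bearing a silyloxy group, which makes it more hindered and inductively deactivated, so it should react much more slowly.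

Step 6
Reactants: 9 (3S,4R,7R)-3,7-dimethyl-7-(triethylsilyloxy)non-8-ene-1,4-diol
Product: 10 (3R,6R,7S)-3,7-dimethyl-3,6,9-tris(triethylsilyloxy)non-1-ene
Conditions: TESOTf (2.4 equiv), 2,6-lutidine, CH2Cl2, −78 °C
Reagents that add atoms: triethylsilyl triflate, CC[Si](CC)(CC)OS(=O)(=O)C(F)(F)F
Why: Silylation of the primary and the secondary hydroxyl. The three triethylsilyl ethers are later removed together in step 13.

Step 7
Reactants: 10 (3R,6R,7S)-3,7-dimethyl-3,6,9-tris(triethylsilyloxy)non-1-ene
Product: 12 (2R,5R,6S)-2,6-dimethyl-2,5,8-tris(triethylsilyloxy)octanal, via ozonide 11 (not isolated)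
Conditions: O3, CH2Cl2, −78 °C; then PPh3, −78 °C to rt
Reagents that add atoms: ozone, [O-][O+]=O
Why: Ozonolysis of the only C=C bond with reductive work-up. The resulting C9 aldehyde has no α-hydrogen, so the C10 centre cannot epimerise.

Step 8
Reactants: 13 but-2-yne-1,4-diol
Product: 14 4-(tert-butyldiphenylsilyloxy)but-2-yn-1-ol
Conditions: TBDPSCl (1 equiv), imidazole, 13 (4 equiv), DMF, 0 °C
Reagents that add atoms: tert-butyldiphenylsilyl chloride, CC(C)(C)[Si](Cl)(c1ccccc1)c1ccccc1
Why: Statistical monosilylation of a symmetrical diol used in excess; the cheap diol is washed out with water.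

Step 9
Reactants: 14 4-(tert-butyldiphenylsilyloxy)but-2-yn-1-ol
Product: 15 4-(tert-butyldiphenylsilyloxy)but-2-ynyl methyl carbonate
Conditions: ClCO2Me, pyridine, CH2Cl2, 0 °C
Reagents that add atoms: methyl chloroformate, COC(=O)Cl
Why: Acylation of the primary propargylic alcohol; the carbonate is the leaving group for step 10.

Step 10
Reactants: 15 4-(tert-butyldiphenylsilyloxy)but-2-ynyl methyl carbonate
Product: 16 methyl 2-[(tert-butyldiphenylsilyloxy)methyl]buta-2,3-dienoate
Conditions: Pd2(dba)3·CHCl3 (2.5 mol%), PPh3 (10 mol%), CO (3 atm), MeOH, 40 °C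
Reagents that add atoms: carbon monoxide, [C-]#[O+]; methanol, CO
Why: Palladium-catalysed carbonylation of a propargylic carbonate. Zerovalent palladium attacks in the SN2′ sense with loss of CO2 to give an allenylpalladium species, CO inserts, and methanolysis releases the 2,3-dienoate. This places C12 on the carbon that becomes C11.

Step 11
Reactants: 16 methyl 2-[(tert-butyldiphenylsilyloxy)methyl]buta-2,3-dienoate
Product: 17 3-[(tert-butyldiphenylsilyloxy)methyl]-4-iodofuran-2(5H)-one
Conditions: I2, NaHCO3, MeCN/H2O, rt
Reagents that add atoms: iodine, II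
Why: Iodolactonisation of a 2,3-allenoate. Iodine activates the distal C=C bond, the ester carbonyl oxygen closes on the terminal carbon, and the ester methyl group is lost. Iodine ends on the central allene carbon, which is the lactone β-carbon C7.

Step 12
Reactants: 12 (2R,5R,6S)-2,6-dimethyl-2,5,8-tris(triethylsilyloxy)octanal; 17 3-[(tert-butyldiphenylsilyloxy)methyl]-4-iodofuran-2(5H)-one
Product: 20 (Z)-3-[(tert-butyldiphenylsilyloxy)methyl]-4-iodo-5-[(2R,5R,6S)-2,6-dimethyl-2,5,8-tris(triethylsilyloxy)octylidene]furan-2(5H)-one, via silyloxyfuran 18 (not isolated), via silyl aldol adduct 19 (not isolated)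
Conditions: TBSOTf (2.5 equiv), iPr2NEt (3 equiv), CH2Cl2, 0 °C to rt; then DBU (2 equiv), rt
Reagents that add atoms: none
Why: Silyl triflate-mediated vinylogous aldol condensation, known for 4-halobutenolides. The lactone is silylated to the 2-silyloxyfuran, whose γ-carbon adds to the silyl-activated aldehyde in a Mukaiyama-type step, and DBU then expels silanolate by an E1cB path. The Z isomer is favoured because the bulky C10 substituent avoids the iodine on C7.

Step 13
Reactants: 20 (Z)-ylidene butenolide tris(triethylsilyl) ether
Product: 21 (Z)-3-[(tert-butyldiphenylsilyloxy)methyl]-4-iodo-5-[(2R,5R,6S)-2,5,8-trihydroxy-2,6-dimethyloctylidene]furan-2(5H)-one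
Conditions: HF·pyridine, pyridine, THF, 0 °C to rt
Reagents that add atoms: none
Why: Buffered fluoride cleavage of the three triethylsilyl ethers. The primary tert-butyldiphenylsilyl ether is far more stable under these conditions, and no nucleophilic alcohol or base is present that could open the enol lactone or displace the iodide.

Step 14
Reactants: 21 iodo ylidene butenolide triol
Product: 23 (Z)-3-[(tert-butyldiphenylsilyloxy)methyl]-5-[(2R,6S)-2-hydroxy-2,6-dimethyl-5,8-dioxooctylidene]-4-iodofuran-2(5H)-one, via alkoxysulfonium salt 22 (not isolated)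
Conditions: (COCl)2, DMSO, CH2Cl2, −78 °C; then iPr2NEt, −78 to −20 °C; used at once
Reagents that add atoms: none
Why: Swern oxidation. Both the secondary and the primary hydroxyl are converted into alkoxysulfonium ions at −78 °C before base is added, so the hydroxy aldehyde cannot close to a lactol and over-oxidise. The tertiary hydroxyl has no α-hydrogen and is returned unchanged, and the cold amine treatment should leave C4 intact.

Step 15
Reactants: 23 open-chain 4-iodo Z-ylidene butenolide keto aldehyde
Product: 26 (4S,6R,10R) ten-membered keto Z-ylidene butenolide with free C6 and C10 hydroxyls and C13 tert-butyldiphenylsilyl ether, via alkenylchromium 24 (not isolated), via chromium alkoxide 25 (not isolated)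
Conditions: CrCl2 (8 equiv), (S)-4-isopropyl-2-[2-(methanesulfonamido)-3-methylphenyl]-4,5-dihydrooxazole (8.8 equiv), Et3N (8.8 equiv), MeCN, rt; then NiCl2·(2,9-dimethyl-1,10-phenanthroline) (0.2 equiv) and slow addition of 23 in THF (final 2 mM), rt; aqueous serine/NaHCO3 work-up
Reagents that add atoms: none
Why: CrCl2 reduces the nickel salt to zerovalent nickel, which inserts into the electron-poor C7–I bond; transfer of the alkenyl group to trivalent chromium gives 24, which adds to the chromium-bound C6 aldehyde to give alkoxide 25, and work-up gives 26. The closest known reactions are intramolecular Nozaki–Hiyama–Kishi alkenyl iodide–aldehyde cyclisations to medium and large rings and the use of β-iodo-α,β-unsaturated esters as the halide partner. The ten-membered ring closes by a 10-exo-trig 1,2-addition that forms C6–C7. Alkenylchromium reagents add to aldehydes much faster than to ketones, and attack on the C3 ketone would put the E C8=C9 bond into a seven-membered ring, so the ketone, the free tertiary hydroxyl and the enol lactone are expected to be left alone. The new C6 centre requires addition to the Si face of the aldehyde. The controlling element is the conformation of the closing chain: with the C10 hydroxyl (the smallest C10 substituent) eclipsing C8=C9 next to the lactone oxygen, the (10R) centre sends C1 over one face of the planar dienyl lactone. The C4 methyl is then pseudo-equatorial, the aldehyde hydrogen lies in the lactone plane beside the C13 side chain and the chromium-bound oxygen points outward, which corresponds to 6R. The chiral sulfonamide ligand on chromium is added to reinforce this preference. Slow addition at high dilution secures ring closure over intermolecular coupling.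

Step 16
Reactants: 26 ten-membered keto diol; 27 3-methylbut-2-enoyl chloride
Product: 28 (4S,6R,10R) C6 3-methylbut-2-enoate of 26 (C10 hydroxyl free, C13 tert-butyldiphenylsilyl ether)
Conditions: pyridine, DMAP (cat.), CH2Cl2, 0 °C
Reagents that add atoms: none
Why: Acylation of the secondary allylic alcohol with retention at C6; the tertiary C10 hydroxyl does not acylate under these conditions. The weak base pyridine at 0 °C limits deconjugation of the acyl group through a vinylketene.

Step 17
Reactants: 28 C6 senecioate silyl ether
Product: 29 (4S,6R,10R) C13 primary alcohol (C6 3-methylbut-2-enoate, C10 hydroxyl free)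
Conditions: HF·pyridine, THF, 0 °C to rt
Reagents that add atoms: none
Why: Fluoride cleavage of the primary tert-butyldiphenylsilyl ether under non-basic conditions that the enol lactone, the senecioate and the ketone tolerate.

Step 18
Reactants: 29 C13 primary alcohol
Product: 30 target, (4S,6R,10R)-13-acetoxy-10-hydroxy-3-oxo ten-membered Z-ylidene butenolide C6 3-methylbut-2-enoate
Conditions: Ac2O, pyridine, CH2Cl2, 0 °C
Reagents that add atoms: acetic anhydride, CC(=O)OC(C)=O
Why: Acetylation of the primary alcohol; without strong acyl-transfer catalysis the tertiary C10 hydroxyl stays free.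

## Compound list

1 | (R)-linalool, (3R)-3,7-dimethylocta-1,6-dien-3-ol | C=C[C@](C)(O)CCC=C(C)C | starting material
2 | (3R)-3,7-dimethyl-3-(triethylsilyloxy)octa-1,6-diene | C=C[C@](C)(O[Si](CC)(CC)CC)CCC=C(C)C | intermediate
3 | (3R)-6,7-epoxy-3,7-dimethyl-3-(triethylsilyloxy)oct-1-ene, epimers at the epoxide CH | C=C[C@](C)(O[Si](CC)(CC)CC)CCC1OC1(C)C | intermediate
4 | (4R)-4-methyl-4-(triethylsilyloxy)hex-5-enal | C=C[C@](C)(O[Si](CC)(CC)CC)CCC=O | intermediate
5 | (E)-crotylboronic acid pinacol ester | C/C=C/CB1OC(C)(C)C(C)(C)O1 | starting material
6 | pinacol borate ester of 7 (not isolated) | C=C[C@](C)(O[Si](CC)(CC)CC)CC[C@@H](OB1OC(C)(C)C(C)(C)O1)[C@@H](C)C=C | intermediate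
7 | (3S,4R,7R)-3,7-dimethyl-7-(triethylsilyloxy)nona-1,8-dien-4-ol | C=C[C@](C)(O[Si](CC)(CC)CC)CC[C@@H](O)[C@@H](C)C=C | intermediate
8 | C6-disiamylboryl, C3-O-disiamylboryl adduct of 7 (not isolated) | C=C[C@](C)(O[Si](CC)(CC)CC)CC[C@@H](OB(C(C)C(C)C)C(C)C(C)C)[C@@H](C)CCB(C(C)C(C)C)C(C)C(C)C | intermediate
9 | (3S,4R,7R)-3,7-dimethyl-7-(triethylsilyloxy)non-8-ene-1,4-diol | C=C[C@](C)(O[Si](CC)(CC)CC)CC[C@@H](O)[C@@H](C)CCO | intermediate
10 | (3R,6R,7S)-3,7-dimethyl-3,6,9-tris(triethylsilyloxy)non-1-ene | C=C[C@](C)(O[Si](CC)(CC)CC)CC[C@@H](O[Si](CC)(CC)CC)[C@@H](C)CCO[Si](CC)(CC)CC | intermediate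
11 | 1,2,4-trioxolane (ozonide) of 10 (not isolated) | C1OOC(O1)[C@](C)(O[Si](CC)(CC)CC)CC[C@@H](O[Si](CC)(CC)CC)[C@@H](C)CCO[Si](CC)(CC)CC | intermediate
12 | (2R,5R,6S)-2,6-dimethyl-2,5,8-tris(triethylsilyloxy)octanal | O=C[C@](C)(O[Si](CC)(CC)CC)CC[C@@H](O[Si](CC)(CC)CC)[C@@H](C)CCO[Si](CC)(CC)CC | intermediate
13 | but-2-yne-1,4-diol | OCC#CCO | starting material
14 | 4-(tert-butyldiphenylsilyloxy)but-2-yn-1-ol | CC(C)(C)[Si](c1ccccc1)(c1ccccc1)OCC#CCO | intermediate
15 | 4-(tert-butyldiphenylsilyloxy)but-2-ynyl methyl carbonate | CC(C)(C)[Si](c1ccccc1)(c1ccccc1)OCC#CCOC(=O)OC | intermediate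
16 | methyl 2-[(tert-butyldiphenylsilyloxy)methyl]buta-2,3-dienoate | C=C=C(CO[Si](c1ccccc1)(c1ccccc1)C(C)(C)C)C(=O)OC | intermediate
17 | 3-[(tert-butyldiphenylsilyloxy)methyl]-4-iodofuran-2(5H)-one | CC(C)(C)[Si](c1ccccc1)(c1ccccc1)OCC1=C(I)COC1=O | intermediate
18 | 2-(tert-butyldimethylsilyloxy)-3-[(tert-butyldiphenylsilyloxy)methyl]-4-iodofuran (not isolated) | CC(C)(C)[Si](c1ccccc1)(c1ccccc1)OCc1c(I)coc1O[Si](C)(C)C(C)(C)C | intermediate
19 | C9-O-tert-butyldimethylsilyl vinylogous aldol adduct of 12 and 17, mixture at C8 and C9 (not isolated) | CC(C)(C)[Si](c1ccccc1)(c1ccccc1)OCC1=C(I)C(OC1=O)C(O[Si](C)(C)C(C)(C)C)[C@](C)(O[Si](CC)(CC)CC)CC[C@@H](O[Si](CC)(CC)CC)[C@@H](C)CCO[Si](CC)(CC)CC | intermediate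
20 | (Z)-3-[(tert-butyldiphenylsilyloxy)methyl]-4-iodo-5-[(2R,5R,6S)-2,6-dimethyl-2,5,8-tris(triethylsilyloxy)octylidene]furan-2(5H)-one | CC(C)(C)[Si](c1ccccc1)(c1ccccc1)OCC1=C(I)/C(=C/[C@](C)(O[Si](CC)(CC)CC)CC[C@@H](O[Si](CC)(CC)CC)[C@@H](C)CCO[Si](CC)(CC)CC)OC1=O | intermediate
21 | (Z)-3-[(tert-butyldiphenylsilyloxy)methyl]-4-iodo-5-[(2R,5R,6S)-2,5,8-trihydroxy-2,6-dimethyloctylidene]furan-2(5H)-one | CC(C)(C)[Si](c1ccccc1)(c1ccccc1)OCC1=C(I)/C(=C/[C@](C)(O)CC[C@@H](O)[C@@H](C)CCO)OC1=O | intermediate
22 | C3,C6-bis(dimethylsulfonio-oxy) dichloride of 21 (not isolated) | CC(C)(C)[Si](c1ccccc1)(c1ccccc1)OCC1=C(I)/C(=C/[C@](C)(O)CC[C@@H](O[S+](C)C)[C@@H](C)CCO[S+](C)C)OC1=O.[Cl-].[Cl-] | intermediate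
23 | (Z)-3-[(tert-butyldiphenylsilyloxy)methyl]-5-[(2R,6S)-2-hydroxy-2,6-dimethyl-5,8-dioxooctylidene]-4-iodofuran-2(5H)-one (key-step precursor) | CC(C)(C)[Si](c1ccccc1)(c1ccccc1)OCC1=C(I)/C(=C/[C@](C)(O)CCC(=O)[C@@H](C)CC=O)OC1=O | intermediate
24 | C7 alkenylchromium dichloride derived from 23 (not isolated) | CC(C)(C)[Si](c1ccccc1)(c1ccccc1)OCC1=C([Cr](Cl)Cl)/C(=C/[C@](C)(O)CCC(=O)[C@@H](C)CC=O)OC1=O | intermediate
25 | C6 chromium alkoxide of 26 (not isolated) | CC(C)(C)[Si](c1ccccc1)(c1ccccc1)OCC1=C2/C(=C/[C@](C)(O)CCC(=O)[C@@H](C)C[C@H]2O[Cr](Cl)Cl)OC1=O | intermediate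
26 | (4S,6R,10R) ten-membered keto Z-ylidene butenolide, C6 and C10 hydroxyls free, C13 tert-butyldiphenylsilyl ether (key-step product) | CC(C)(C)[Si](c1ccccc1)(c1ccccc1)OCC1=C2/C(=C/[C@](C)(O)CCC(=O)[C@@H](C)C[C@H]2O)OC1=O | intermediate
27 | 3-methylbut-2-enoyl chloride | CC(C)=CC(=O)Cl | starting material
28 | (4S,6R,10R) C6 3-methylbut-2-enoate of 26 | CC(C)(C)[Si](c1ccccc1)(c1ccccc1)OCC1=C2/C(=C/[C@](C)(O)CCC(=O)[C@@H](C)C[C@H]2OC(=O)C=C(C)C)OC1=O | intermediate
29 | (4S,6R,10R) C13 alcohol, C6 3-methylbut-2-enoate | OCC1=C2/C(=C/[C@](C)(O)CCC(=O)[C@@H](C)C[C@H]2OC(=O)C=C(C)C)OC1=O | intermediate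
30 | CNP0186726.1 | CC(=O)OCC1=C2/C(=C/[C@](C)(O)CCC(=O)[C@@H](C)C[C@H]2OC(=O)C=C(C)C)OC1=O | target

## Step count and uncertain steps

Total: 18 steps. Longest linear sequence: 14 steps (steps 1 to 7 and 12 to 18, from 1); the butenolide branch (steps 8 to 11) joins at step 12.

**Step 15 (key step).**
- Most likely failure: poor facial selectivity at the C6 aldehyde. The preference for the Si face rests on a conformational model of a flexible ten-membered transition state, and the ligand sense is not assured to match it.
- Other failures: protonolysis of the alkenylchromium (reductive loss of iodine), intermolecular coupling if ring closure is slow, and base- or Lewis acid-induced aldol cyclisation of the 1,4-dicarbonyl unit.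
- Fallback: if addition occurs mainly on the Re face, step 15 sets out from 23 as before and delivers the (6S)-epimer of 26 F1. Mitsunobu esterification of F1 with 3-methylbut-2-enoic acid (PPh3, DIAD, toluene, 0 °C) inverts C6 and installs the senecioate in one operation, the tertiary hydroxyl being inert, and the route is rejoined at 28.

**Step 5.**
- Most likely failure: competing hydroboration of the vinyl group on C10, because both alkenes are monosubstituted and the discrimination is only steric and inductive.
- Fallback, setting out from 7: cross-metathesis with vinylboronic acid pinacol ester (second-generation Hoveyda–Grubbs catalyst, CH2Cl2, 40 °C) engages only the unhindered C5=C6 vinyl group, since an alkene on a fully substituted allylic carbon does not take part, and gives the (E)-alkenylboronate F2. Oxidation with NaBO3 in THF/H2O gives the C6 aldehyde as its lactol with the C3 hydroxyl F3. Reduction with NaBH4 in MeOH opens the lactol to diol 9, where the route is rejoined.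

**Step 12.**
- Most likely failure: slow addition to the hindered α-quaternary aldehyde, followed by retro-aldol cleavage or incomplete elimination under DBU. Further risks are ionisation of the silyloxymethyl group on the electron-rich silyloxyfuran and loss of iodide by addition–elimination.
- Fallback, setting out from 17 and 12: C–C bond formation and elimination are separated. Compound 17 is converted with TIPSOTf/Et3N into the isolable 2-(triisopropylsilyloxy)furan F4. A BF3·OEt2-mediated vinylogous Mukaiyama aldol addition to 12 at −78 °C gives the free C9 aldol F5. MsCl/Et3N gives the C9 mesylate F6, and brief treatment with DBU eliminates the sulfonate to give 20.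

**Step 14.**
- Most likely failure: closure of the intermediate hydroxy aldehyde to a lactol and over-oxidation to the γ-lactone if activation of both hydroxyls is incomplete. Aldol condensation of the keto aldehyde on warming with amine is a second risk.
- Fallback, setting out from 21: the two oxidations are staged. Selective silylation of the primary hydroxyl (TESCl, imidazole, CH2Cl2, −40 °C) gives the C6 triethylsilyl ether F7. Dess–Martin periodinane with NaHCO3 oxidises the C3 hydroxyl to the ketone F8. HF·pyridine/pyridine frees the primary alcohol to give the keto alcohol F9, and a second Dess–Martin oxidation gives 23.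

## Further compounds

F1 | step 15 | (4S,6S,10R)-6-epimer of 26 | CC(C)(C)[Si](c1ccccc1)(c1ccccc1)OCC1=C2/C(=C/[C@](C)(O)CCC(=O)[C@@H](C)C[C@@H]2O)OC1=O
F2 | step 5 | (3S,4R,7R,1E)-1-(pinacolboryl)-3,7-dimethyl-7-(triethylsilyloxy)nona-1,8-dien-4-ol | C=C[C@](C)(O[Si](CC)(CC)CC)CC[C@@H](O)[C@@H](C)/C=C/B1OC(C)(C)C(C)(C)O1
F3 | step 5 | (4S,5R)-4-methyl-5-[(3R)-3-methyl-3-(triethylsilyloxy)pent-4-enyl]tetrahydrofuran-2-ol, anomers | C=C[C@](C)(O[Si](CC)(CC)CC)CC[C@H]1OC(O)C[C@@H]1C
F4 | step 12 | 3-[(tert-butyldiphenylsilyloxy)methyl]-4-iodo-2-(triisopropylsilyloxy)furan | CC(C)[Si](Oc1occ(I)c1CO[Si](c1ccccc1)(c1ccccc1)C(C)(C)C)(C(C)C)C(C)C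
F5 | step 12 | free C9 aldol adduct of 12 and 17, mixture at C8 and C9 | CC(C)(C)[Si](c1ccccc1)(c1ccccc1)OCC1=C(I)C(OC1=O)C(O)[C@](C)(O[Si](CC)(CC)CC)CC[C@@H](O[Si](CC)(CC)CC)[C@@H](C)CCO[Si](CC)(CC)CC
F6 | step 12 | C9 methanesulfonate of F5 | CC(C)(C)[Si](c1ccccc1)(c1ccccc1)OCC1=C(I)C(OC1=O)C(OS(C)(=O)=O)[C@](C)(O[Si](CC)(CC)CC)CC[C@@H](O[Si](CC)(CC)CC)[C@@H](C)CCO[Si](CC)(CC)CC
F7 | step 14 | C6 triethylsilyl ether of 21 | CC(C)(C)[Si](c1ccccc1)(c1ccccc1)OCC1=C(I)/C(=C/[C@](C)(O)CC[C@@H](O)[C@@H](C)CCO[Si](CC)(CC)CC)OC1=O
F8 | step 14 | C3 ketone, C6 triethylsilyl ether | CC(C)(C)[Si](c1ccccc1)(c1ccccc1)OCC1=C(I)/C(=C/[C@](C)(O)CCC(=O)[C@@H](C)CCO[Si](CC)(CC)CC)OC1=O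
F9 | step 14 | C3 ketone, C6 primary alcohol | CC(C)(C)[Si](c1ccccc1)(c1ccccc1)OCC1=C(I)/C(=C/[C@](C)(O)CCC(=O)[C@@H](C)CCO)OC1=O
A1 | alternative 1 | tris-silyl-protected ten-membered keto Z-ylidene butenolide | CC(C)(C)[Si](C)(C)OCC1=C2/C(=C/[C@](C)(O[Si](CC)(CC)CC)CCC(=O)[C@@H](C)C[C@H]2O[Si](C)(C)C(C)(C)C)OC1=O
A2 | alternative 1 | ten-membered Z-β-iodoenone (C8 ketone, exocyclic C7=C11 iodoalkene) | CC(C)(C)[Si](C)(C)OC/C(I)=C1/C(=O)C[C@](C)(O[Si](CC)(CC)CC)CCC(=O)[C@@H](C)C[C@H]1O[Si](C)(C)C(C)(C)C
A3 | alternative 2 | ten-membered keto Z-ylidene butenolide, C10 methoxymethyl ether, C6 and C13 silyl ethers | CC(C)(C)[Si](C)(C)OCC1=C2/C(=C/[C@](C)(OCOC)CCC(=O)[C@@H](C)C[C@H]2O[Si](C)(C)C(C)(C)C)OC1=O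
A4 | alternative 2 | cyclohexane-fused butenolide with C3 vinyl carbinol and C8 2-(methoxymethoxy)propenyl group, trans | C=C[C@@]1(O)[C@@H](C)C[C@@H](O[Si](C)(C)C(C)(C)C)C2=C(CO[Si](C)(C)C(C)(C)C)C(=O)O[C@@]12/C=C(\C)OCOC
A5 | alternative 3 | ten-membered Z-ylidene butenolide with C6 alcohol and exocyclic C4 methylene enone | CC(C)(C)[Si](C)(C)OCC1=C2/C(=C/[C@](C)(O)CCC(=O)C(=C)C[C@H]2O)OC1=O
A6 | alternative 3 | open-chain 4-formyl Z-ylidene butenolide with 2-(bromomethyl)enone terminus | CC(C)(C)[Si](C)(C)OCC1=C(C=O)/C(=C/[C@](C)(O)CCC(=O)C(=C)CBr)OC1=O
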